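Retrosynthetic cuts: (a) a CO2H is put back on the free CH of the central ring (ring A) that lies between the bridge-bearing carbon and the C–OH carbon; (b) the ArCH2–CH2Ar bond of the ethano bridge is cut, at the stage of a 3-aryl-3,4-dihydroisocoumarin, into a ring A methyl carbanion and 3-(benzyloxy)benzaldehyde; (c) ring A is cut at C1–C6 and C3–C4 into methyl crotonate and a γ-benzylated acetoacetate; (d) that keto ester is cut at its γ-C–CH2Ar bond.
Enabling feature: the bridge carbon on ring A is meta to both oxygens, so neither can activate it. The ring CH next to it is ortho to OH and para to OMe, so the target is the decarboxylated form of a 2-hydroxy-4-methoxy-6-alkylbenzoic acid (orsellinate pattern).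
A carboxyl parked on that CH does four jobs: it acidifies the ortho CH3 (dienolate), it tells the two oxygens apart (only one is hydrogen-bonded to it), it traps the new alkoxide as a temporary δ-lactone, and it leaves as CO2 because its ipso carbon is easily protonated.
Forward order: benzylation of the acetoacetate dianion, ring A by Michael–Dieckmann annulation and aromatisation (the ring construction places every substituent), 4-O-methylation, 2-O-benzylation, fragment union with lactone closure, one hydrogenolysis that opens the lactone and removes three benzyl groups, decarboxylation.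
Stereochemistry: the target has no stereocentre. The stereocentres of the cyclohexanedione and C3 of the lactone arise without control and are erased by aromatisation and hydrogenolysis.

Key step: step 6

Assumption: 4-(benzyloxy)benzyl chloride and 3-(benzyloxy)benzaldehyde are taken as catalogue chemicals; ring A is numbered as a benzoate (C1 carries the carboxyl carbon, C6 the methyl or bridge carbon).

Step 1
Reactants: 1 methyl acetoacetate; 2 4-(benzyloxy)benzyl chloride
Product: 4 methyl 5-[4-(benzyloxy)phenyl]-3-oxopentanoate, via acetoacetate dianion 3 (not isolated)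
Conditions: NaH, THF, 0 °C; n-BuLi, 0 °C; then 2, 0 °C to rt; aq NH4Cl
Reagents that add atoms: sodium hydride [Na+].[H-]; n-butyllithium [Li]CCCC (they supply only the counter-ions of 3; no atom of them stays in 4)
Why: Acetoacetate dianion γ-alkylation: the terminal carbanion of 3 is far more basic and nucleophilic than the internal one, so the reactive benzylic chloride should be taken up at C4 only, which puts the future C3 benzyl group of ring A on the chain before the ring exists.

Step 2
Reactants: 4 methyl 5-[4-(benzyloxy)phenyl]-3-oxopentanoate; 5 methyl crotonate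
Product: 7 methyl 3-[4-(benzyloxy)benzyl]-6-methyl-2,4-dioxocyclohexane-1-carboxylate, via Michael adduct 6 (not isolated)
Conditions: NaOMe (1.5 equiv), MeOH, reflux; then aq HCl
Reagents that add atoms: none
Why: Michael addition of the keto ester α-carbon to the crotonate followed by Dieckmann-type closure of the ketone γ-CH2 on the crotonate ester (the only six-membered option) is the classical dihydroresorcylate annulation, it is pulled forward by the stable 1,3-dione enolate, and the three stereocentres, formed without control, vanish in step 3.

Step 3
Reactants: 7 methyl 3-[4-(benzyloxy)benzyl]-6-methyl-2,4-dioxocyclohexane-1-carboxylate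
Product: 9 methyl 3-[4-(benzyloxy)benzyl]-2,4-dihydroxy-6-methylbenzoate, via 3-bromo dione 8 (not isolated)
Conditions: Br2 (1.0 equiv), DMF, 0 °C; then Li2CO3, 80 °C
Reagents that add atoms: bromine BrBr (its Br is carried only by 8 and is lost again on the way to 9)
Why: Bromination–dehydrobromination aromatisation of a dihydroresorcylate: the enol carbon C3 is brominated much faster than either arene, enolisation of C4=O towards C5 then allows 1,4-loss of HBr (H-6, Br-3) and tautomerisation to the benzenoid ring, while Li2CO3 keeps the medium free of HBr for the sake of the benzyl ether.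

Step 4
Reactants: 9 methyl 3-[4-(benzyloxy)benzyl]-2,4-dihydroxy-6-methylbenzoate
Product: 10 methyl 3-[4-(benzyloxy)benzyl]-2-hydroxy-4-methoxy-6-methylbenzoate
Conditions: MeI (1.1 equiv), K2CO3 (1.1 equiv), acetone, rt to reflux
Reagents that add atoms: iodomethane CI
Why: Regioselective Williamson etherification as known for orsellinates: the 2-OH is tied up in a hydrogen bond to the ester carbonyl and is the poorer nucleophile, so a slight excess of MeI should methylate the more acidic 4-OH only, and this is the point at which the carboxyl helper tells the two ring A oxygens apart.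

Step 5
Reactants: 10 methyl 3-[4-(benzyloxy)benzyl]-2-hydroxy-4-methoxy-6-methylbenzoate
Product: 11 methyl 2-(benzyloxy)-3-[4-(benzyloxy)benzyl]-4-methoxy-6-methylbenzoate
Conditions: BnBr, K2CO3, DMF, 60 °C
Reagents that add atoms: benzyl bromide BrCc1ccccc1
Why: Williamson benzylation under more forcing conditions breaks the chelate and masks the last acidic proton before the carbanion step, with a group that falls in the hydrogenolysis of step 7 at no extra cost.

Step 6
Reactants: 11 methyl 2-(benzyloxy)-3-[4-(benzyloxy)benzyl]-4-methoxy-6-methylbenzoate; 12 3-(benzyloxy)benzaldehyde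
Product: 15 (±)-8-(benzyloxy)-7-[4-(benzyloxy)benzyl]-3-[3-(benzyloxy)phenyl]-6-methoxy-3,4-dihydroisocoumarin, via toluate carbanion 13 (not isolated), via lithium alkoxide 14 (not isolated)
Conditions: LDA (1.2 equiv), THF, −78 °C; then 12, −78 °C to rt; aq NH4Cl
Reagents that add atoms: lithium diisopropylamide [Li+].CC(C)[N-]C(C)C (supplies only the lithium of 13 and 14; no atom of it stays in 15)
Why: LDA, pre-complexed to the ester carbonyl, removes a proton of the neighbouring C6 methyl group to give the o-quinodimethane-type dienolate 13, whose exocyclic CH2 adds to the aldehyde carbon of 12 and so forms the central C–C bond of the bridge, after which alkoxide 14 attacks the adjacent ester and expels methoxide. The closest known reaction type is the lateral-lithiation (toluate anion) aldol–lactonisation that is the standard entry to 3-aryl-3,4-dihydroisocoumarins. The δ-lactone closes by 6-exo-trig acyl substitution, which should be fast because alkoxide and ester are held ortho to each other on ring A, and this closure makes the reversible carbonyl addition irreversible. The new stereocentre C3 has no controlling element, should form as the racemate, and needs no control because step 7 turns it into a CH2 group. The step needs deprotonation at the CH3 and not at the diarylmethane CH2 or the OCH2Ph groups, and addition to 12 rather than self-acylation; only the CH3 is both next to and conjugated with the ester, LDA at −78 °C is kinetically too weak for the other sites, and the ester, flanked by OBn and CH3 and twisted out of the ring plane, resists intermolecular attack. At one stroke the step completes the carbon skeleton and turns a doubly ortho-substituted ester that would be hard to saponify into a benzylic lactone that hydrogen can open.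

Step 7
Reactants: 15 (±)-8-(benzyloxy)-7-[4-(benzyloxy)benzyl]-3-[3-(benzyloxy)phenyl]-6-methoxy-3,4-dihydroisocoumarin
Product: 17 2-hydroxy-3-(4-hydroxybenzyl)-6-[2-(3-hydroxyphenyl)ethyl]-4-methoxybenzoic acid, via triphenol lactone 16 (not isolated)
Conditions: H2 (3–4 bar), 10% Pd/C, EtOH–AcOH, rt to 40 °C
Reagents that add atoms: none
Why: Palladium-catalysed hydrogenolysis should cleave the three aryl benzyl ethers and then the benzylic C3–O bond of the lactone (a cyclic benzyl ester), which opens the temporary ring to the CH2–CH2 bridge, deletes the stereocentre and frees the acid without any saponification, while the diarylmethane C–C bonds and the OMe group are inert.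

Step 8
Reactants: 17 2-hydroxy-3-(4-hydroxybenzyl)-6-[2-(3-hydroxyphenyl)ethyl]-4-methoxybenzoic acid
Product: 18 3-[2-(3-hydroxyphenyl)ethyl]-6-(4-hydroxybenzyl)-5-methoxyphenol (target CNP0112925.0)
Conditions: DMF, 120 °C, Ar
Reagents that add atoms: none
Why: Thermal protodecarboxylation of an electron-rich salicylic acid: the ortho OH and para OMe make ipso protonation at C1 (keto tautomer, β-keto acid-like) easy, so CO2 should leave under neutral conditions as it does from orsellinic and cannabinoid-type acids, and the helper is gone without touching the phenols.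

Compound list
1 | methyl acetoacetate | CC(=O)CC(=O)OC | starting material
2 | 4-(benzyloxy)benzyl chloride | ClCc1ccc(OCc2ccccc2)cc1 | starting material
3 | sodium lithium dianion of methyl acetoacetate (not isolated) | [Na+].[Li+].[CH2-]C(=O)[CH-]C(=O)OC | intermediate
4 | methyl 5-[4-(benzyloxy)phenyl]-3-oxopentanoate | COC(=O)CC(=O)CCc1ccc(OCc2ccccc2)cc1 | intermediate
5 | methyl crotonate, methyl (E)-but-2-enoate | C/C=C/C(=O)OC | starting material
6 | dimethyl 2-{3-[4-(benzyloxy)phenyl]propanoyl}-3-methylpentanedioate, diastereomer mixture (not isolated) | COC(=O)CC(C)C(C(=O)OC)C(=O)CCc1ccc(OCc2ccccc2)cc1 | intermediate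
7 | methyl 3-[4-(benzyloxy)benzyl]-6-methyl-2,4-dioxocyclohexane-1-carboxylate, mixture of diastereomers and enol tautomers | COC(=O)C1C(C)CC(=O)C(Cc2ccc(OCc3ccccc3)cc2)C1=O | intermediate
8 | methyl 3-bromo-3-[4-(benzyloxy)benzyl]-6-methyl-2,4-dioxocyclohexane-1-carboxylate, diastereomer mixture (not isolated) | COC(=O)C1C(C)CC(=O)C(Br)(Cc2ccc(OCc3ccccc3)cc2)C1=O | intermediate
9 | methyl 3-[4-(benzyloxy)benzyl]-2,4-dihydroxy-6-methylbenzoate | COC(=O)c1c(C)cc(O)c(Cc2ccc(OCc3ccccc3)cc2)c1O | intermediate
10 | methyl 3-[4-(benzyloxy)benzyl]-2-hydroxy-4-methoxy-6-methylbenzoate | COC(=O)c1c(C)cc(OC)c(Cc2ccc(OCc3ccccc3)cc2)c1O | intermediate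
11 | methyl 2-(benzyloxy)-3-[4-(benzyloxy)benzyl]-4-methoxy-6-methylbenzoate | COC(=O)c1c(C)cc(OC)c(Cc2ccc(OCc3ccccc3)cc2)c1OCc1ccccc1 | intermediate
12 | 3-(benzyloxy)benzaldehyde | O=Cc1cccc(OCc2ccccc2)c1 | starting material
13 | lithium salt of the C6-methyl carbanion of 11 (not isolated) | [Li+].[CH2-]c1cc(OC)c(Cc2ccc(OCc3ccccc3)cc2)c(OCc2ccccc2)c1C(=O)OC | intermediate
14 | lithium alkoxide of the racemic 1,2-diarylethanol adduct of 13 and 12 (not isolated) | [Li+].[O-]C(Cc1cc(OC)c(Cc2ccc(OCc3ccccc3)cc2)c(OCc2ccccc2)c1C(=O)OC)c1cccc(OCc2ccccc2)c1 | intermediate
15 | (±)-8-(benzyloxy)-7-[4-(benzyloxy)benzyl]-3-[3-(benzyloxy)phenyl]-6-methoxy-3,4-dihydroisocoumarin (racemic at C3) | O=C1OC(c2cccc(OCc3ccccc3)c2)Cc2cc(OC)c(Cc3ccc(OCc4ccccc4)cc3)c(OCc3ccccc3)c21 | intermediate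
16 | (±)-8-hydroxy-7-(4-hydroxybenzyl)-3-(3-hydroxyphenyl)-6-methoxy-3,4-dihydroisocoumarin (not isolated) | O=C1OC(c2cccc(O)c2)Cc2cc(OC)c(Cc3ccc(O)cc3)c(O)c21 | intermediate
17 | 2-hydroxy-3-(4-hydroxybenzyl)-6-[2-(3-hydroxyphenyl)ethyl]-4-methoxybenzoic acid | OC(=O)c1c(CCc2cccc(O)c2)cc(OC)c(Cc2ccc(O)cc2)c1O | intermediate
18 | 3-[2-(3-hydroxyphenyl)ethyl]-6-(4-hydroxybenzyl)-5-methoxyphenol, achiral | COc1cc(CCc2cccc(O)c2)cc(O)c1Cc1ccc(O)cc1 | target

Total step count: 8. Longest linear sequence: 8 steps (1 to 18); 2, 5 and 12 enter as bought compounds.

Steps most likely to fail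

Step 6. The carbonyl addition is reversible, and the alkoxide must close on a doubly ortho-flanked ester. If closure is slow, the adduct may revert and the carbanion may be lost to proton transfer and self-acylation. The fallback sets out from 11 and comes back at 17. It replaces the addition–lactonisation by an irreversible SN2 capture and releases the acid in a different way. Carbanion 13 is generated from 11 with LDA and alkylated with commercial 3-(benzyloxy)benzyl bromide (BrCc1cccc(OCc2ccccc2)c1) to give the open bibenzyl ester methyl 2-(benzyloxy)-3-[4-(benzyloxy)benzyl]-6-{2-[3-(benzyloxy)phenyl]ethyl}-4-methoxybenzoate F1. Hydrogenolysis (H2, Pd/C, EtOAc–MeOH) should give methyl 2-hydroxy-3-(4-hydroxybenzyl)-6-[2-(3-hydroxyphenyl)ethyl]-4-methoxybenzoate F2. Its ester is saponified with KOH in aqueous ethylene glycol at about 120 °C, as is usual for resorcylate esters of this type, and acidification returns to 17. Any loss of CO2 under these conditions only anticipates step 8.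

Step 7. The hydrogenolysis may stall after the O-debenzylations. The secondary benzylic C3–O bond of the lactone sits on a ring with only a meta oxygen and is cleaved slowly, and forcing conditions may start ring saturation. The fallback sets out from 15 and comes back at 17. It opens the lactone by elimination instead of reduction. KOtBu in THF–DMSO at rt removes a C4 proton (benzylic and vinylogously activated by the lactone carbonyl) and expels the carboxylate from C3 (E1cB). This should give (E)-2-(benzyloxy)-3-[4-(benzyloxy)benzyl]-6-{2-[3-(benzyloxy)phenyl]ethenyl}-4-methoxybenzoic acid F3. Ordinary hydrogenation (H2, 1 bar, Pd/C, EtOAc–MeOH) then saturates the stilbene double bond and removes the three benzyl ethers to give 17.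

Step 2. Michael addition to the weakly electrophilic crotonate is reversible, and the Dieckmann closure must use a secondary, benzyl-substituted carbon, so the sequence may stall at the open adduct or revert. The fallback sets out from 2 and comes back at 9, and steps 1 to 3 are skipped. Ring A is bought instead of built. Commercial methyl 2,4-dihydroxy-6-methylbenzoate (COC(=O)c1c(C)cc(O)cc1O), used in excess, is benzylated with 2 under mild Lewis acid catalysis (ZnCl2 or Sc(OTf)3, CH2Cl2–dioxane, 0 °C to rt). This is a Friedel–Crafts reaction at C3, the position ortho to both hydroxyl groups, as in the C3 alkylation of resorcylate esters with allylic cations. Regiocontrol against C5 is the price of this route, and the isomer would have to be removed by chromatography.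

Further compounds
F1 | step 6 | methyl 2-(benzyloxy)-3-[4-(benzyloxy)benzyl]-6-{2-[3-(benzyloxy)phenyl]ethyl}-4-methoxybenzoate | COC(=O)c1c(CCc2cccc(OCc3ccccc3)c2)cc(OC)c(Cc2ccc(OCc3ccccc3)cc2)c1OCc1ccccc1
F2 | step 6 | methyl 2-hydroxy-3-(4-hydroxybenzyl)-6-[2-(3-hydroxyphenyl)ethyl]-4-methoxybenzoate | COC(=O)c1c(CCc2cccc(O)c2)cc(OC)c(Cc2ccc(O)cc2)c1O
F3 | step 7 | (E)-2-(benzyloxy)-3-[4-(benzyloxy)benzyl]-6-{2-[3-(benzyloxy)phenyl]ethenyl}-4-methoxybenzoic acid | OC(=O)c1c(/C=C/c2cccc(OCc3ccccc3)c2)cc(OC)c(Cc2ccc(OCc3ccccc3)cc2)c1OCc1ccccc1
F0 | step 2 | none | none
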